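At 8.00 h, the last green reading, the flask still had to run to 20 h, so I reckoned forward from the solid and the target.

| flask | solid substrate | catalyst | remark | time |
|---|---|---|---|---|
| green | 0.085 M | 0.11 mM | the very flask that is asked about, followed so far |  |
| red | 0.057 M | 0.11 mM | run made earlier |  |
| flask | 0.085 M | 0.11 mM |  | 20 h |

- green (time / h: target / %, solid substrate / %): 1.00: 0.4, 95.6; 3.00: 4.6, 90.9; 5.00: 8.9, 84.3; 8.00: 17.3, 73.4
- red (time / h: target / %, solid substrate / %): 5.00: 13.6, 75.8; 10.0: 32.5, 51.9; 15.0: 52.6, 25.6; 20.0: 75.4, 4.6

(each reading ± 1 percentage point)

- given per volume of solution although it is solid: solid substrate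
- the analysis behind the earlier runs scatters by 1 percentage point, standard deviation
- at the start none of the solid substrate is in solution

- how much target there is at 20 h, in percent of the solid substrate charged
- the change that raises the amount of target at 20 h, in percent of the solid substrate charged most ("none" if none brings more than 2 percentage points) (summer / dawn / autumn / none)
- amount of target at 20 h, in percent of the solid substrate charged, after summer

- summer: doubling the dissolution coefficient of the solid substrate, all else as stated
- dawn: doubling the amount of catalyst, all else as stated
- autumn: doubling the solubility of the solid substrate, all else as stated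

Between 5.00 h and 20.0 h the red solid fell at 2.71 mM h⁻¹. The green solid fell at 2.70 mM h⁻¹, about the same. The green charge of 0.085 M was larger than the red charge of 0.057 M. So I took the unseen dissolved pool as standing still (a quasi-steady state) and watched what left it. Red gave 86.8 % for the capture share, the target gained per solid lost while the pool stands, so target grew at 2.35 mM h⁻¹. Green would keep 35.2 % of its solid at 20 h, so the rate should last, and counting on from 8.00 h gave 50.5 %. The weak link was that single green reading, with its scatter of 1 percentage point. I reforged it from the red target line, which runs back to zero at 1.70 h. That line gives green 50.6 %, and I committed to it.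

The forecast said 50.5 %, dawn as the best change and 57 % after summer: “Doubling dissolution only saturates the catalyst”.

The flask gave 50.1 %, with autumn best: it gained 36 points, summer 35 points and dawn 9.2 points. After summer it held 84.9 %, against the forecast's 57 %.

    starting material → side product (k = 0.00860 h⁻¹)
    2 starting material → self-condensation product (k = 6.20 × 10⁻⁴ L mol⁻¹ h⁻¹)
    solid substrate ⇌ starting material, rate k3*(cs3 - [starting material]) while solid is left; crystals form when [starting material] > cs3 (solubility = 0.0600 M, k = 0.0510 h⁻¹)
    starting material + catalyst → catalyst + target (k = 3100 L mol⁻¹ h⁻¹)
    starting material → uncatalysed product (k = 0.0330 h⁻¹)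

In the flask at 20 h, 56.2 % had passed beyond solid and starting material, and the capture share makes that 48.8 % target. In the neighbour flask, with 6.6 × 10⁻⁵ M of catalyst, I scaled capture with catalyst against an unchanged leak. The share becomes 79.8 %, and 49.6 % had passed, which gives 39.6 %. That neighbour flask held 41.2 % target.

All runs are calculated from invented constants, and the scatter is random.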